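**Strategy.** Ring A of the flavanone carries oxygen at C5, C7 and C8a (O1) around the acyl-bearing C4a. This alternating pattern is that of a cinnamoyl triketide. The route therefore cuts the C4a–C5 bond (C1'–C2' of the chalcone). A 4-hydroxy-2-pyranone with a 2-oxo-4-arylbut-3-enyl chain at C6 is opened by Mg(OMe)2 to a trioxo ester. That ester refolds by Claisen condensation and gives the whole phloroglucinol ring and the chalcone enone in one operation. The precursor holds the complete ring B with its hydroxylated C10 chain. Its phenol is masked only as a silyl ether, which methoxide removes in the same flask. Chalcone isomerase then sets C2 in the last step.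

Key step: step 8

Remarks on the chemistry
- The target is read as the (2S)-flavanone with an E side-chain alkene. C2 is its only stereocentre.
- C2' and C6' of the chalcone interchange by rotation about the C1'–carbonyl bond. The bond made in the key step therefore ends up as C4a–C5 or as C4a–C8a, depending only on which ortho-hydroxyl later closes ring C.
- Assumption: recombinant chalcone isomerase (EC 5.5.1.6, Medicago sativa gene expressed in E. coli) counts as an accessible catalyst.
- The aryl–allyl bond is made from an arylmagnesium and not by phenoxide C-alkylation, which suffers from O-alkylation and over-alkylation.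
- Ring B carries no acid-labile acetal. The phenol, the ortho allylic alkene and the tertiary alcohol together are prone to chroman formation and dehydration in acid.
- Both the folding step and the enzyme are better served by a free 4-hydroxyl.

Step 1
Reactants: 1 geranyl acetate [(2E)-3,7-dimethylocta-2,6-dien-1-yl acetate]
Product: 2 racemic (2E)-5-(3,3-dimethyloxiran-2-yl)-3-methylpent-2-en-1-yl acetate (6,7-epoxygeranyl acetate)
Conditions: mCPBA (1.05 equiv), CH2Cl2, 0 °C
Reagents that add atoms: mCPBA, O=C(OO)c1cccc(Cl)c1
Why: Prilezhaev epoxidation picks the electron-richer C6=C7 alkene because the C2=C3 alkene is deactivated by the allylic acetoxy group, and the racemic epoxide carbon becomes a CH2 group in step 2, so its configuration does not matter.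

Step 2
Reactants: 2 racemic 6,7-epoxygeranyl acetate
Product: 3 (2E)-3,7-dimethyloct-2-ene-1,7-diol
Conditions: LiAlH4, THF, 0 °C to rt; Na2SO4·10H2O quench
Reagents that add atoms: none
Why: In this LiAlH4 reduction, hydride opens the trisubstituted epoxide in SN2 fashion at its less substituted carbon to leave the tertiary C7 alcohol and removes the acetate in the same operation, while the isolated E-trisubstituted alkene is inert.

Step 3
Reactants: 3 (2E)-3,7-dimethyloct-2-ene-1,7-diol
Product: 4 (6E)-8-bromo-2,6-dimethyloct-6-en-2-ol
Conditions: CBr4 (1.05 equiv), PPh3 (1.1 equiv), CH2Cl2, −30 to 0 °C; short silica plug, used at once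
Reagents that add atoms: carbon tetrabromide, BrC(Br)(Br)Br
Why: In this Appel reaction the alkoxyphosphonium salt forms only at the unhindered primary allylic hydroxyl and is displaced by bromide in SN2 manner without allylic shift or loss of E geometry, the tertiary alcohol being too hindered to react.

Step 4
Reactants: 5 4-bromo-2-iodophenol; 4 (6E)-8-bromo-2,6-dimethyloct-6-en-2-ol
Product: 8 4-bromo-2-[(2E)-7-hydroxy-3,7-dimethyloct-2-en-1-yl]phenol, via dimagnesiated bromophenol 6 (not isolated), via chloromagnesium alkoxide 7 (not isolated)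
Conditions: 5: MeMgCl (1.0 equiv), LiCl, THF, −30 °C, then iPrMgCl·LiCl (1.1 equiv), −30 to 0 °C; 4: MeMgCl (1.0 equiv), THF, −78 °C; combine, CuBr·SMe2 (10 mol %), −30 to 0 °C; aq. NH4Cl
Reagents that add atoms: none
Why: Iodine–magnesium exchange on the preformed magnesium phenoxide takes the iodide and spares the bromide, and the copper-catalysed allylic substitution (arylmagnesium in excess over monovalent copper, so a diarylcuprate is the carrier) attacks the primary carbon of the allylic bromide in SN2 sense with the E-alkene retained, both hydroxyl protons having been removed beforehand by MeMgCl so that no aryl metal is lost.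

Step 5
Reactants: 8 4-bromo-2-[(2E)-7-hydroxy-3,7-dimethyloct-2-en-1-yl]phenol
Product: 9 (6E)-8-{5-bromo-2-[(tert-butyldimethylsilyl)oxy]phenyl}-2,6-dimethyloct-6-en-2-ol
Conditions: TBSCl (1.1 equiv), imidazole (2.2 equiv), CH2Cl2, 0 °C to rt
Reagents that add atoms: tert-butyldimethylsilyl chloride, CC(C)(C)[Si](C)(C)Cl
Why: This standard silyl ether formation takes the phenol and leaves the tertiary alcohol untouched for steric reasons, and the silyl group prevents formation of the phenoxide that would deactivate the cinnamamide towards acylation in step 7.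

Step 6
Reactants: 9 silyl-protected aryl bromide; 10 N-methoxy-N-methylacrylamide
Product: 11 (2E)-3-{4-[(tert-butyldimethylsilyl)oxy]-3-[(2E)-7-hydroxy-3,7-dimethyloct-2-en-1-yl]phenyl}-N-methoxy-N-methylprop-2-enamide
Conditions: Pd(OAc)2 (5 mol %), P(o-tol)3 (10 mol %), Et3N, MeCN, 85 °C
Reagents that add atoms: none
Why: In this Mizoroki–Heck reaction zerovalent palladium inserts into the C–Br bond, syn insertion of the terminal acrylamide and syn β-hydride elimination give the E-cinnamamide, and the hindered trisubstituted side-chain alkene (meta to the palladium-bearing carbon) cannot compete.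

Step 7
Reactants: 12 4-hydroxy-6-methyl-2H-pyran-2-one; 11 cinnamic Weinreb amide
Product: 15 6-[(3E)-4-{4-[(tert-butyldimethylsilyl)oxy]-3-[(2E)-7-hydroxy-3,7-dimethyloct-2-en-1-yl]phenyl}-2-oxobut-3-en-1-yl]-4-hydroxy-2H-pyran-2-one (silyl-protected pyranone precursor), via dilithiated pyranone 13 (not isolated), via tetrahedral lithium chelate 14 (not isolated)
Conditions: 12 (2.5 equiv), LiN(iPr)2 (5.0 equiv), THF–DMPU, −78 to −30 °C; 11, −78 to −20 °C; cold 1 M HCl to pH 3
Reagents that add atoms: none
Why: In this Weinreb ketone synthesis the last-formed and most reactive carbanion of the pyranone dianion (the C6 methyl carbon) attacks the amide carbonyl, the N-methoxy lithium chelate 14 survives until the acid quench and so prevents over-addition, and the excess dianion absorbs the proton of the tertiary alcohol.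

Step 8
Reactants: 15 silyl-protected pyranone precursor
Product: 18 (2E)-3-{4-hydroxy-3-[(2E)-7-hydroxy-3,7-dimethyloct-2-en-1-yl]phenyl}-1-(2,4,6-trihydroxyphenyl)prop-2-en-1-one (chalcone), via free-phenol pyranone 16 (not isolated), via methyl trioxo ester 17 (not isolated)
Conditions: Mg(OMe)2 (10 equiv, commercial solution), dry degassed MeOH, Ar, reflux; poured into ice-cold 1 M HCl (pH 3), EtOAc; rapid chromatography on an acid-washed phase
Reagents that add atoms: none
Why: Methoxide first removes the aryl silyl ether (16) and then adds to the lactone carbonyl, so the pyranone opens to the magnesium-chelated methyl 3,5,7-trioxo ester 17, whose C6 carbanion (between the C5 ketone and the cinnamoyl C7 ketone) attacks the ester carbon C1, and loss of methoxide with threefold enolisation gives the aromatic ring A. The closest known reaction type is the Claisen (Dieckmann-type) cyclisation of 3,5,7-trioxo esters and of 6-(2-oxoalkyl)-4-hydroxy-2-pyranones to acylphloroglucinols. The single ring closes in a 6-(enolexo)-exo-trig acyl substitution that forms the C1'–C2' bond of the chalcone. No stereocentre is formed and both E-alkenes are spectators. The step needs C6-to-C1 Claisen folding instead of C2-to-C7 aldol folding (styryl resorcylate): water-free Mg(OMe)2 keeps the ester unsaponified and holds the three ketones as chelated enolates, so the ester is the only electrophile left, and the ring B phenoxide released in the flask pushes electron density through the styryl unit into C7 and the β-carbon, which disfavours aldol attack and methoxide 1,4-addition. The same phenoxide conjugation holds the product in the open chalcone form in base, and the cold quench to pH 3 keeps ring C from closing before step 9.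

Step 9
Reactants: 18 chalcone
Product: 19 (2S)-5,7-dihydroxy-2-{4-hydroxy-3-[(2E)-7-hydroxy-3,7-dimethyloct-2-en-1-yl]phenyl}-2,3-dihydro-4H-chromen-4-one (target)
Conditions: chalcone isomerase (EC 5.5.1.6, recombinant), KH2PO4/K2HPO4 buffer (50 mM, pH 7.0), 10 vol % DMSO, Ar, 25 °C; citric acid to pH 4, EtOAc
Reagents that add atoms: none
Why: In this enzymatic intramolecular oxa-Michael addition (chalcone–flavanone isomerisation) the isomerase binds the 2',4',6'-trihydroxychalcone so that the 2'-oxyanion reaches only one face of the β-carbon, which sets C2 as S, and the configuration is protected by the large rate advantage over the spontaneous non-selective closure and by the absence of any later step.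

Compound list
1 | geranyl acetate | C/C(=C\COC(C)=O)CCC=C(C)C | starting material
2 | racemic (2E)-5-(3,3-dimethyloxiran-2-yl)-3-methylpent-2-en-1-yl acetate | C/C(=C\COC(C)=O)CCC1OC1(C)C | intermediate
3 | (2E)-3,7-dimethyloct-2-ene-1,7-diol | C/C(=C\CO)CCCC(C)(C)O | intermediate
4 | (6E)-8-bromo-2,6-dimethyloct-6-en-2-ol | C/C(=C\CBr)CCCC(C)(C)O | intermediate
5 | 4-bromo-2-iodophenol | Oc1ccc(Br)cc1I | starting material
6 | chloromagnesium 4-bromo-2-(chloromagnesio)phenoxide (not isolated) | Cl[Mg]Oc1ccc(Br)cc1[Mg]Cl | intermediate
7 | chloromagnesium alkoxide of 4 (not isolated) | C/C(=C\CBr)CCCC(C)(C)O[Mg]Cl | intermediate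
8 | 4-bromo-2-[(2E)-7-hydroxy-3,7-dimethyloct-2-en-1-yl]phenol | C/C(=C\Cc1cc(Br)ccc1O)CCCC(C)(C)O | intermediate
9 | (6E)-8-{5-bromo-2-[(tert-butyldimethylsilyl)oxy]phenyl}-2,6-dimethyloct-6-en-2-ol | C/C(=C\Cc1cc(Br)ccc1O[Si](C)(C)C(C)(C)C)CCCC(C)(C)O | intermediate
10 | N-methoxy-N-methylacrylamide | C=CC(=O)N(C)OC | starting material
11 | (2E)-3-{4-[(tert-butyldimethylsilyl)oxy]-3-[(2E)-7-hydroxy-3,7-dimethyloct-2-en-1-yl]phenyl}-N-methoxy-N-methylprop-2-enamide | C/C(=C\Cc1cc(/C=C/C(=O)N(C)OC)ccc1O[Si](C)(C)C(C)(C)C)CCCC(C)(C)O | intermediate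
12 | 4-hydroxy-6-methyl-2H-pyran-2-one | Cc1cc(O)cc(=O)o1 | starting material
13 | dilithiated 4-hydroxy-6-methyl-2-pyranone, O4 and C6-methyl (not isolated) | [Li]Cc1cc(O[Li])cc(=O)o1 | intermediate
14 | tetrahedral lithium chelate from 13 and 11, racemic at the new carbon (not isolated) | C/C(=C\Cc1cc(/C=C/C(O[Li])(Cc2cc(O[Li])cc(=O)o2)N(C)OC)ccc1O[Si](C)(C)C(C)(C)C)CCCC(C)(C)O[Li] | intermediate
15 | silyl-protected 4-hydroxy-6-[(E)-2-oxo-4-arylbut-3-enyl]-2-pyranone (key-step precursor) | C/C(=C\Cc1cc(/C=C/C(=O)Cc2cc(O)cc(=O)o2)ccc1O[Si](C)(C)C(C)(C)C)CCCC(C)(C)O | intermediate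
16 | free-phenol pyranone, present as its magnesium salt (not isolated) | C/C(=C\Cc1cc(/C=C/C(=O)Cc2cc(O)cc(=O)o2)ccc1O)CCCC(C)(C)O | intermediate
17 | methyl (8E)-9-{4-hydroxy-3-[(2E)-7-hydroxy-3,7-dimethyloct-2-en-1-yl]phenyl}-3,5,7-trioxonon-8-enoate, present as its magnesium chelate (not isolated) | C/C(=C\Cc1cc(/C=C/C(=O)CC(=O)CC(=O)CC(=O)OC)ccc1O)CCCC(C)(C)O | intermediate
18 | 4,2',4',6'-tetrahydroxy-3-[(2E)-7-hydroxy-3,7-dimethyloct-2-en-1-yl]chalcone (key-step product) | C/C(=C\Cc1cc(/C=C/C(=O)c2c(O)cc(O)cc2O)ccc1O)CCCC(C)(C)O | intermediate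
19 | (2S)-5,7-dihydroxy-2-{4-hydroxy-3-[(2E)-7-hydroxy-3,7-dimethyloct-2-en-1-yl]phenyl}-2,3-dihydro-4H-chromen-4-one | C/C(=C\Cc1cc([C@@H]2CC(=O)c3c(O)cc(O)cc3O2)ccc1O)CCCC(C)(C)O | target

Total step count: 9. Longest linear sequence: 9 steps (1 to 19). Compounds 5, 10 and 12 are purchased and enter directly.

Steps most likely to fail

Step 8.
- What may go wrong: the opened chain may fold the other way, with the C2 carbanion adding to the C7 ketone and dehydrating to a resorcylate. The pyranone anion may resist methoxide attack. Ring C may also close without facial control during the quench.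
- Fallback: ring A is brought in ready-made instead of being folded. It sets out from amide 11 and returns at chalcone 18.
- Phloroglucinol is converted with MOMCl and iPr2NEt into 1,3,5-tris(methoxymethoxy)benzene F1.
- n-BuLi (THF, 0 °C) lithiates it between two acetal oxygens to 2,4,6-tris(methoxymethoxy)phenyllithium F2.
- Two equivalents of this aryllithium (one is spent on the tertiary hydroxyl) add to 11 at −78 °C in a Weinreb ketone synthesis and give the fully protected chalcone F3.
- K2CO3 in MeOH removes the aryl silyl ether to give the tris(methoxymethyl) chalcone F4.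
- Dilute HCl in MeOH at room temperature cleaves the three acetals, the two that flank the carbonyl being especially labile.

Step 9.
- What may go wrong: the enzyme may bind a substrate with the lipophilic C10 chain poorly. The uncatalysed ring closure, which has no facial preference, then competes and enantiopurity erodes.
- Fallback: cyclisation without stereocontrol followed by resolution with recycling. It sets out from 18 and returns at 19.
- NaOAc in refluxing EtOH closes 18 to the racemic flavanone F5.
- Preparative chromatography on an amylose tris(3,5-dimethylphenylcarbamate) phase separates 19 from the (2R)-flavanone F6.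
- The unwanted enantiomer is reopened with aqueous KOH and a cold acid quench to 18 and fed back.

Step 7.
- What may go wrong: the delocalised carbanion may add in conjugate fashion to the cinnamamide instead of attacking the amide carbonyl. The sparingly soluble dianion may also react sluggishly, so that proton transfer takes over.
- Fallback: aldol addition and oxidation in place of acylation. It sets out from 11 and returns at 15.
- iBu2AlH (THF, −78 °C) reduces 11 to the silyl-protected cinnamaldehyde F7.
- Dianion 13 adds in 1,2 fashion to this aldehyde, the best-established reaction of that dianion, and gives the racemic allylic alcohol F8.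
- MnO2 in CH2Cl2 oxidises the cinnamyl-type alcohol to ketone 15.

Further compounds
F1 | step 8 | 1,3,5-tris(methoxymethoxy)benzene | COCOc1cc(OCOC)cc(OCOC)c1
F2 | step 8 | 2,4,6-tris(methoxymethoxy)phenyllithium | COCOc1cc(OCOC)c([Li])c(OCOC)c1
F3 | step 8 | 4-O-TBS-2',4',6'-tris-O-(methoxymethyl) chalcone | C/C(=C\Cc1cc(/C=C/C(=O)c2c(OCOC)cc(OCOC)cc2OCOC)ccc1O[Si](C)(C)C(C)(C)C)CCCC(C)(C)O
F4 | step 8 | 2',4',6'-tris-O-(methoxymethyl) chalcone with free 4-hydroxyl | C/C(=C\Cc1cc(/C=C/C(=O)c2c(OCOC)cc(OCOC)cc2OCOC)ccc1O)CCCC(C)(C)O
F5 | step 9 | racemic flavanone | C/C(=C\Cc1cc(C2CC(=O)c3c(O)cc(O)cc3O2)ccc1O)CCCC(C)(C)O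
F6 | step 9 | (2R)-flavanone | C/C(=C\Cc1cc([C@H]2CC(=O)c3c(O)cc(O)cc3O2)ccc1O)CCCC(C)(C)O
F7 | step 7 | (2E)-3-{4-[(tert-butyldimethylsilyl)oxy]-3-[(2E)-7-hydroxy-3,7-dimethyloct-2-en-1-yl]phenyl}prop-2-enal | C/C(=C\Cc1cc(/C=C/C=O)ccc1O[Si](C)(C)C(C)(C)C)CCCC(C)(C)O
F8 | step 7 | racemic 6-[(3E)-2-hydroxy-4-arylbut-3-en-1-yl]-4-hydroxy-2H-pyran-2-one (aryl as in 15) | C/C(=C\Cc1cc(/C=C/C(O)Cc2cc(O)cc(=O)o2)ccc1O[Si](C)(C)C(C)(C)C)CCCC(C)(C)O
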